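**Plan**

- Ring letters: A and C are the benzo and pyranone rings of the 2,3-diarylchromone, B the 4-hydroxyphenyl on C2, D the methoxyphenyl ring on C3, E the second pyranone and F its benzo ring.
- Retrosynthesis: the three benzyl ethers are removed last; ring E is cut at O1–C2 and C2–C3 (chalcone from a ring D aldehyde and a ring F acetophenone), and the formyl carbon is cut from ring D back to a bromide.
- Ring C is cut at C4–C4a and O1–C2 to phloroglucinol and an α-aryl β-ketoester, itself cut between the α-carbon and the aroyl carbonyl into an ethyl arylacetate and an aroyl chloride.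
- Enabling feature: ring A (C4a, C5 to C8, C8a, with oxygens on C5, C7 and C8a) is phloroglucinol; its threefold symmetry makes every ring carbon and every hydroxyl equivalent, so C4–C4a and O1–C2 can form at any site without protection, and O1–C2=C3–C4=O maps onto the ketoester.
- Forward order: ring C closes onto ring A with rings B and D already in place, O7 is methylated, the ring D bromide becomes CHO, ring F is joined by aldol condensation, ring E is closed oxidatively, and hydrogenolysis finishes.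
- Stereochemistry: the target has no stereocentre; the racemic α-carbon of the ketoester and the E-alkene of the chalcone are both erased on the way.

Key step: step 3

Remark: rotation about the C3–ring D bond is taken as free (no axial chirality assigned), and (5-bromo-2-methoxyphenyl)acetic acid, 4-(benzyloxy)benzoyl chloride, phloroglucinol and 2,4,6-trihydroxyacetophenone are taken as purchasable.

**Step 1**
Reactants: 1 (5-bromo-2-methoxyphenyl)acetic acid
Product: 2 ethyl (5-bromo-2-methoxyphenyl)acetate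
Conditions: EtOH, H2SO4 (cat.), reflux
Reagents that add atoms: ethanol, CCO
Why: Fischer esterification of an unhindered arylacetic acid in excess ethanol is driven to the ester by mass action, and the aryl bromide and methyl ether are inert to it.

**Step 2**
Reactants: 2 ethyl (5-bromo-2-methoxyphenyl)acetate; 3 4-(benzyloxy)benzoyl chloride
Product: 4 ethyl 3-[4-(benzyloxy)phenyl]-2-(5-bromo-2-methoxyphenyl)-3-oxopropanoate (racemic)
Conditions: LiN(SiMe3)2 (2.1 equiv), THF, −78 °C; then 3, −78 to 0 °C; aq NH4Cl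
Reagents that add atoms: none
Why: In this crossed Claisen-type C-acylation the lithium enolate of the arylacetate attacks the non-enolisable aroyl chloride at carbon, and the second equivalent of base deprotonates the more acidic β-ketoester as it forms, which stops a second acylation.

**Step 3**
Reactants: 4 ethyl 3-[4-(benzyloxy)phenyl]-2-(5-bromo-2-methoxyphenyl)-3-oxopropanoate; 5 phloroglucinol
Product: 8 2-[4-(benzyloxy)phenyl]-3-(5-bromo-2-methoxyphenyl)-5,7-dihydroxy-4H-chromen-4-one, via aroylketene 6 (not isolated), via acylphloroglucinol diketone 7 (not isolated)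
Conditions: anhydrous 5 (2 equiv), neat melt, 240 °C, N2 stream (EtOH and H2O swept out), 30–60 min
Reagents that add atoms: none
Why: Heating the enolised ketoester 4 expels ethanol to give aroylketene 6, whose ketene carbon acylates a ring carbon of phloroglucinol (directly, or by O-acylation and acyl shift) to make the C4–C4a bond in diketone 7, after which an ortho hydroxyl adds to the ring B ketone and water is lost to make the O1–C2 bond. The closest known reaction type is the Mentzer thermal chromone synthesis from phloroglucinol and β-ketoesters, which covers aroylacetates and α-substituted ketoesters. Ring C closes by 6-exo-trig attack of the phenolic oxygen on the ketone carbonyl, followed by dehydration of the hemiketal to the aromatic pyranone. No stereocentre is formed, and the racemic α-carbon of 4 ends as sp2 C3. The step needs chromone in place of the Pechmann coumarin and a single ring A regiochemistry: without acid the ketene carbon, not the hindered diaryl-flanked ketone, is the electrophile that meets the arene, and the threefold symmetry of phloroglucinol makes every carbon and every hydroxyl equivalent, so only one chromone can arise. Excess 5 keeps the product, which still has a free 7-hydroxyl and nucleophilic C6 and C8, from being acylated again.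

**Step 4**
Reactants: 8 2-[4-(benzyloxy)phenyl]-3-(5-bromo-2-methoxyphenyl)-5,7-dihydroxy-4H-chromen-4-one
Product: 9 2-[4-(benzyloxy)phenyl]-3-(5-bromo-2-methoxyphenyl)-5-hydroxy-7-methoxy-4H-chromen-4-one
Conditions: MeI (1.1 equiv), K2CO3 (1.2 equiv), acetone, reflux
Reagents that add atoms: iodomethane, CI
Why: In this Williamson etherification the 7-hydroxyl is the free and more acidic one (vinylogous acid para to the C4 carbonyl), whereas the 5-hydroxyl is tied up in a hydrogen bond to the C4 carbonyl, so one equivalent of MeI should methylate O7 only.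

**Step 5**
Reactants: 9 2-[4-(benzyloxy)phenyl]-3-(5-bromo-2-methoxyphenyl)-5-hydroxy-7-methoxy-4H-chromen-4-one
Product: 10 3-{2-[4-(benzyloxy)phenyl]-5-hydroxy-7-methoxy-4-oxo-4H-chromen-3-yl}-4-methoxybenzaldehyde
Conditions: Pd(OAc)2 (cat.), di(1-adamantyl)-n-butylphosphine, TMEDA, CO/H2 (1:1, 5 bar), toluene, 100 °C
Reagents that add atoms: carbon monoxide, [C-]#[O+]
Why: In this palladium-catalysed reductive carbonylation (formylation) of an aryl bromide, oxidative addition to zerovalent palladium, CO insertion and hydrogenolysis of the acylpalladium release the aldehyde under conditions that leave ethers, the pyranone and a chelated phenol untouched.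

**Step 6**
Reactants: 11 2,4,6-trihydroxyacetophenone
Product: 12 1-[2,4-bis(benzyloxy)-6-hydroxyphenyl]ethan-1-one
Conditions: BnBr (2.1 equiv), K2CO3 (2.2 equiv), DMF, rt
Reagents that add atoms: benzyl bromide, BrCc1ccccc1
Why: In this Williamson benzylation the para hydroxyl and one of the two equivalent ortho hydroxyls react, while the remaining ortho hydroxyl is deactivated by its hydrogen bond to the acetyl carbonyl.

**Step 7**
Reactants: 10 3-{2-[4-(benzyloxy)phenyl]-5-hydroxy-7-methoxy-4-oxo-4H-chromen-3-yl}-4-methoxybenzaldehyde; 12 1-[2,4-bis(benzyloxy)-6-hydroxyphenyl]ethan-1-one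
Product: 13 (E)-1-[2,4-bis(benzyloxy)-6-hydroxyphenyl]-3-(3-{2-[4-(benzyloxy)phenyl]-5-hydroxy-7-methoxy-4-oxo-4H-chromen-3-yl}-4-methoxyphenyl)prop-2-en-1-one
Conditions: KOH (aq, excess), EtOH/THF, rt
Reagents that add atoms: none
Why: In this Claisen–Schmidt condensation the methyl ketone enolate adds to the non-enolisable aldehyde and E1cB loss of water gives the conjugated E-enone, while the 5-phenoxide formed in base makes ring C a poorer acceptor for hydroxide.

**Step 8**
Reactants: 13 (E)-1-[2,4-bis(benzyloxy)-6-hydroxyphenyl]-3-(3-{2-[4-(benzyloxy)phenyl]-5-hydroxy-7-methoxy-4-oxo-4H-chromen-3-yl}-4-methoxyphenyl)prop-2-en-1-one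
Product: 14 2-[4-(benzyloxy)phenyl]-3-{5-[5,7-bis(benzyloxy)-4-oxo-4H-chromen-2-yl]-2-methoxyphenyl}-5-hydroxy-7-methoxy-4H-chromen-4-one
Conditions: I2 (cat.), DMSO, 130 °C
Reagents that add atoms: none
Why: In this iodine-catalysed oxidative cyclisation of a 2'-hydroxychalcone the one free ortho hydroxyl closes ring E by 6-endo-trig oxa-Michael addition and iodination–elimination at the α-carbon installs the C2=C3 double bond, DMSO reoxidising HI to I2 so that only a catalytic amount of I2 is present and iodination of ring A is limited.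

**Step 9**
Reactants: 14 2-[4-(benzyloxy)phenyl]-3-{5-[5,7-bis(benzyloxy)-4-oxo-4H-chromen-2-yl]-2-methoxyphenyl}-5-hydroxy-7-methoxy-4H-chromen-4-one
Product: 15 3-[5-(5,7-dihydroxy-4-oxo-4H-chromen-2-yl)-2-methoxyphenyl]-5-hydroxy-2-(4-hydroxyphenyl)-7-methoxy-4H-chromen-4-one (CNP0288914.0)
Conditions: H2 (1 atm), 10% Pd/C, THF/MeOH, rt
Reagents that add atoms: none
Why: Catalytic hydrogenolysis cleaves the three benzylic C–O bonds, while the aryl methyl ethers and the aryl-conjugated pyranone double bonds are not expected to be reduced at 1 atm and room temperature.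

**Compound list**

1 | (5-bromo-2-methoxyphenyl)acetic acid | COc1ccc(Br)cc1CC(=O)O | starting material
2 | ethyl (5-bromo-2-methoxyphenyl)acetate | CCOC(=O)Cc1cc(Br)ccc1OC | intermediate
3 | 4-(benzyloxy)benzoyl chloride | O=C(Cl)c1ccc(OCc2ccccc2)cc1 | starting material
4 | ethyl 3-[4-(benzyloxy)phenyl]-2-(5-bromo-2-methoxyphenyl)-3-oxopropanoate (racemic, enolisable) | CCOC(=O)C(c1cc(Br)ccc1OC)C(=O)c1ccc(OCc2ccccc2)cc1 | intermediate
5 | phloroglucinol (benzene-1,3,5-triol) | Oc1cc(O)cc(O)c1 | starting material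
6 | 3-[4-(benzyloxy)phenyl]-2-(5-bromo-2-methoxyphenyl)-3-oxoprop-1-en-1-one (aroylketene, formed in the melt) | O=C=C(c1cc(Br)ccc1OC)C(=O)c1ccc(OCc2ccccc2)cc1 | intermediate
7 | 1-[4-(benzyloxy)phenyl]-2-(5-bromo-2-methoxyphenyl)-3-(2,4,6-trihydroxyphenyl)propane-1,3-dione (racemic, formed in the melt) | O=C(c1c(O)cc(O)cc1O)C(c1cc(Br)ccc1OC)C(=O)c1ccc(OCc2ccccc2)cc1 | intermediate
8 | 2-[4-(benzyloxy)phenyl]-3-(5-bromo-2-methoxyphenyl)-5,7-dihydroxy-4H-chromen-4-one | Oc1cc(O)c2c(=O)c(-c3cc(Br)ccc3OC)c(-c3ccc(OCc4ccccc4)cc3)oc2c1 | intermediate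
9 | 2-[4-(benzyloxy)phenyl]-3-(5-bromo-2-methoxyphenyl)-5-hydroxy-7-methoxy-4H-chromen-4-one | COc1cc(O)c2c(=O)c(-c3cc(Br)ccc3OC)c(-c3ccc(OCc4ccccc4)cc3)oc2c1 | intermediate
10 | 3-{2-[4-(benzyloxy)phenyl]-5-hydroxy-7-methoxy-4-oxo-4H-chromen-3-yl}-4-methoxybenzaldehyde | COc1cc(O)c2c(=O)c(-c3cc(C=O)ccc3OC)c(-c3ccc(OCc4ccccc4)cc3)oc2c1 | intermediate
11 | 2,4,6-trihydroxyacetophenone | CC(=O)c1c(O)cc(O)cc1O | starting material
12 | 1-[2,4-bis(benzyloxy)-6-hydroxyphenyl]ethan-1-one | CC(=O)c1c(O)cc(OCc2ccccc2)cc1OCc1ccccc1 | intermediate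
13 | (E)-1-[2,4-bis(benzyloxy)-6-hydroxyphenyl]-3-(3-{2-[4-(benzyloxy)phenyl]-5-hydroxy-7-methoxy-4-oxo-4H-chromen-3-yl}-4-methoxyphenyl)prop-2-en-1-one | COc1cc(O)c2c(=O)c(-c3cc(/C=C/C(=O)c4c(O)cc(OCc5ccccc5)cc4OCc4ccccc4)ccc3OC)c(-c3ccc(OCc4ccccc4)cc3)oc2c1 | intermediate
14 | 2-[4-(benzyloxy)phenyl]-3-{5-[5,7-bis(benzyloxy)-4-oxo-4H-chromen-2-yl]-2-methoxyphenyl}-5-hydroxy-7-methoxy-4H-chromen-4-one | COc1cc(O)c2c(=O)c(-c3cc(-c4cc(=O)c5c(OCc6ccccc6)cc(OCc6ccccc6)cc5o4)ccc3OC)c(-c3ccc(OCc4ccccc4)cc3)oc2c1 | intermediate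
15 | 3-[5-(5,7-dihydroxy-4-oxo-4H-chromen-2-yl)-2-methoxyphenyl]-5-hydroxy-2-(4-hydroxyphenyl)-7-methoxy-4H-chromen-4-one | COc1cc(O)c2c(=O)c(-c3cc(-c4cc(=O)c5c(O)cc(O)cc5o4)ccc3OC)c(-c3ccc(O)cc3)oc2c1 | target

**Step count and risks**

Total step count: 9. Longest linear sequence: 8 (steps 1, 2, 3, 4, 5, 7, 8, 9); step 6 prepares the ring F partner.

Steps most likely to fail:

Step 3. At 240 °C the water released may hydrolyse and decarboxylate the ketoester, the benzyl ether may be lost or migrate, and traces of acid may divert the condensation towards arene attack on the ketone and lactonisation. The fallback sets out from 1 and 5 and comes back at 8. Friedel–Crafts acylation of 5 with acid 1 in BF3·OEt2 at 80 °C should give the deoxybenzoin 2-(5-bromo-2-methoxyphenyl)-1-(2,4,6-trihydroxyphenyl)ethan-1-one F1. O-Aroylation with 3 (2.2 equiv) and K2CO3 in refluxing acetone, with Baker–Venkataraman-type O-to-C aroyl shift onto the benzylic carbon and cyclodehydration, should give 2-[4-(benzyloxy)phenyl]-3-(5-bromo-2-methoxyphenyl)-5-hydroxy-4-oxo-4H-chromen-7-yl 4-(benzyloxy)benzoate F2. Methanolysis of the 7-ester (K2CO3, MeOH, rt) then returns to 8.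

Step 5. Hydrodebromination may outrun CO insertion, a phenol may trap the acylpalladium as an aryl ester, or the 5-hydroxy-4-keto chelate may sequester the catalyst. The fallback sets out from 9 and comes back at 10. Suzuki–Miyaura vinylation with potassium vinyltrifluoroborate K[CH2=CHBF3] (PdCl2(dppf), Cs2CO3, THF/H2O, 80 °C) should give 2-[4-(benzyloxy)phenyl]-3-(5-ethenyl-2-methoxyphenyl)-5-hydroxy-7-methoxy-4H-chromen-4-one F3. Lemieux–Johnson cleavage (OsO4 cat., NaIO4, 2,6-lutidine, dioxane/H2O, rt) then delivers 10.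

Step 7. Hydroxide may add at C2 of ring C and open the pyranone by retro-Claisen cleavage faster than the electron-rich aldehyde undergoes aldol addition. The fallback sets out from 10 and comes back at 14, so that steps 7 and 8 are both bypassed. Pinnick oxidation (NaClO2, NaH2PO4, 2-methyl-2-butene, t-BuOH/H2O) should give 3-{2-[4-(benzyloxy)phenyl]-5-hydroxy-7-methoxy-4-oxo-4H-chromen-3-yl}-4-methoxybenzoic acid F4. Steglich esterification with phenol 12 (EDC·HCl, DMAP, CH2Cl2) should give 2-acetyl-3,5-bis(benzyloxy)phenyl 3-{2-[4-(benzyloxy)phenyl]-5-hydroxy-7-methoxy-4-oxo-4H-chromen-3-yl}-4-methoxybenzoate F5. Baker–Venkataraman rearrangement with the non-nucleophilic base LiN(SiMe3)2 (THF, −78 °C to rt) should give 1-[2,4-bis(benzyloxy)-6-hydroxyphenyl]-3-(3-{2-[4-(benzyloxy)phenyl]-5-hydroxy-7-methoxy-4-oxo-4H-chromen-3-yl}-4-methoxyphenyl)propane-1,3-dione F6. Cyclodehydration (cat. H2SO4, AcOH, 60 °C) then closes ring E to 14.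

**Further compounds**

F1 | step 3 | 2-(5-bromo-2-methoxyphenyl)-1-(2,4,6-trihydroxyphenyl)ethan-1-one | COc1ccc(Br)cc1CC(=O)c1c(O)cc(O)cc1O
F2 | step 3 | 2-[4-(benzyloxy)phenyl]-3-(5-bromo-2-methoxyphenyl)-5-hydroxy-4-oxo-4H-chromen-7-yl 4-(benzyloxy)benzoate | COc1ccc(Br)cc1-c1c(-c2ccc(OCc3ccccc3)cc2)oc2cc(OC(=O)c3ccc(OCc4ccccc4)cc3)cc(O)c2c1=O
F3 | step 5 | 2-[4-(benzyloxy)phenyl]-3-(5-ethenyl-2-methoxyphenyl)-5-hydroxy-7-methoxy-4H-chromen-4-one | COc1cc(O)c2c(=O)c(-c3cc(C=C)ccc3OC)c(-c3ccc(OCc4ccccc4)cc3)oc2c1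
F4 | step 7 | 3-{2-[4-(benzyloxy)phenyl]-5-hydroxy-7-methoxy-4-oxo-4H-chromen-3-yl}-4-methoxybenzoic acid | COc1cc(O)c2c(=O)c(-c3cc(C(=O)O)ccc3OC)c(-c3ccc(OCc4ccccc4)cc3)oc2c1
F5 | step 7 | 2-acetyl-3,5-bis(benzyloxy)phenyl 3-{2-[4-(benzyloxy)phenyl]-5-hydroxy-7-methoxy-4-oxo-4H-chromen-3-yl}-4-methoxybenzoate | COc1cc(O)c2c(=O)c(-c3cc(C(=O)Oc4cc(OCc5ccccc5)cc(OCc5ccccc5)c4C(C)=O)ccc3OC)c(-c3ccc(OCc4ccccc4)cc3)oc2c1
F6 | step 7 | 1-[2,4-bis(benzyloxy)-6-hydroxyphenyl]-3-(3-{2-[4-(benzyloxy)phenyl]-5-hydroxy-7-methoxy-4-oxo-4H-chromen-3-yl}-4-methoxyphenyl)propane-1,3-dione | COc1cc(O)c2c(=O)c(-c3cc(C(=O)CC(=O)c4c(O)cc(OCc5ccccc5)cc4OCc4ccccc4)ccc3OC)c(-c3ccc(OCc4ccccc4)cc3)oc2c1
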